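**Compound numbering.** The numbers 1–32 are fixed by the steps below and are used in every section.

## Analysis of the target

The target (32) is a linear phlorotannin of the fuhalol type: seven benzene rings, lettered A to G in the order of the SMILES string, joined only by six diaryl ether oxygens and carrying seventeen free phenolic hydroxyls. Each ring is numbered from the carbon that holds the ether oxygen towards the preceding ring (ring A from its own ether carbon). Ring A is then a 2,4,6-trihydroxyphenyl end group, rings B, D and F are 3,5-dihydroxy rings linked through C1 and C4, ring E is linked through the adjacent carbons C1 and C6 with hydroxyls at C3 and C5, and ring G is a 3,4,5-trihydroxyphenyl end group. Ring C is the odd one: five contiguous carbons bear oxygen (C1 to ring B, C6 to ring D, hydroxyls at C5, C4 and C3) and only C2 bears hydrogen. There is no stereocentre and no axis that would be configurationally stable, so every problem is one of regiochemistry and reactivity. The free polyphenol, above all the pyrogallol-type arrays of rings C and G, is oxidised by air as soon as phenoxides are present, so all hydroxyls should stay masked as methyl ethers until the last step. The hard part is the ether bonds: each of the six oxygens sits on one carbon flanked by two oxygenated carbons, and in the B–O–C and D–O–E bonds the second carbon carries an ortho aryloxy group as well. For D–O–E an SNAr reaction is open, because C1 of ring E is meta to the oxygens at C3 and C5; for B–O–C it is not, since the C4 oxygen of ring C is para to C1. The strategy rests on reading ring C as two pieces: C3, C4, C5 and C6 with their four oxygens are the four carbons of a squaric ester, and C1–C2 is a vinyl group that already carries the ring B oxygen on C1, so the B–O–C bond is never made by arylation.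

## Retrosynthetic reasoning

**Deprotection.** The seventeen O–CH3 bonds of the permethylated heptamer 31 are cut last to give 32. Methyl ethers are the one protecting group that passes organolithium, copper, peracid and thermal steps alike, and the building blocks already carry them. The forward reaction has to cleave all of them by Lewis acid without touching the diaryl ethers.

**Ring C to ring D.** The bond between the C6 oxygen of ring C and C1 of ring D is cut, which divides 31 into the three-ring phenol 21 and the four-ring bromide 30. The cut is placed here because C1 of ring D has hydrogen on both sides, so the hindered partner is the phenoxide and the unhindered partner the bromide, the arrangement an Ullmann coupling tolerates. It also brings the product of the ring expansion together with the other half only two steps from the end.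

**Telling the two para oxygens of ring C apart.** Phenol 21 needs a free C6 hydroxyl and a methylated C3 oxygen. It is traced back through silyl ether 20 to phenol 19, in which the C6 oxygen bears the silyl group and the C3 oxygen is free. The forward steps are one methylation and one desilylation.

**Ring C itself.** In 19 the C2–C3 bond of ring C is cut and the C3–C6 unit is folded back into a four-membered ring, which leads to the cyclobutenone 16. This removes the need for a pentaoxygenated benzene building block and for any arylation at the di-ortho-substituted ring B oxygen. The forward reaction is a thermal ring opening to a dienylketene followed by six-electron ring closure and aromatisation.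

**Vinyl to squarate.** The bond between the quaternary carbon of 16 (the future C6) and the vinyl carbon (the future C1) is cut. This gives, through alcohol 15, dimethyl squarate 13 and the vinyllithium 14. The two carbonyl groups of 13 are equivalent, so the addition has no regiochemical issue, and silylation of 15 gives 16.

**The aryloxyvinyl anion.** Vinyllithium 14 comes from stannane 12 by tin–lithium exchange, 12 from the ynol ether 11 by hydrostannation, and 11 from the dichlorovinyl ether 8. The vinyl–oxygen bond of 8 is cut to the ring A–B phenol 5 and trichloroethylene 6, which reacts by way of dichloroacetylene 7. The hindered phenoxide of 5 thus attacks a linear sp carbon, where crowding does not matter. Direct lithiation of an aryl vinyl ether is avoided because the ring hydrogens that lie between two oxygens would compete.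

**Ring A to ring B.** The ether bond between C1 of ring A and C1 of ring B is cut: 5 comes from benzyl ether 4, and 4 from the hindered phenol 3 and bromide 2, the benzyl ether of 1. The bromide side again has no ortho substituent.

**Ring E to ring F.** In 30 the bond between the C6 oxygen of ring E and C1 of ring F is cut to give phenol 29 and boronic acid 25. An oxidative copper coupling is chosen in place of an Ullmann coupling because the bromine on ring D must survive for the union with 21.

**Ring D to ring E.** Phenol 29 comes from aldehyde 27 by oxidation of the formyl group to a hydroxyl, and the bond between the C4 oxygen of ring D and C1 of ring E in 27 is cut to 1 and the fluoroaldehyde 26. Both sides of this ether are hindered, so it is made by SNAr, where the formyl group activates the fluorinated carbon and then becomes the C6 oxygen of ring E.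

**Ring F to ring G.** Boronic acid 25 comes from bromide 23, and the bond between the C4 oxygen of ring F and C1 of ring G is cut to 1 and boronic acid 22. Compound 1 thus serves three times, for rings B, D and F.

## Alternatives that were turned down

**Alternative 1:** Both ether bonds of ring E are cut at once, which gives three fragments: the ring A–B–C–D phenol A3, the ring F–G phenol A4, and A2, the hexafluorophosphate of the cyclopentadienylruthenium cation bound η6 to 1,2-dichloro-3,5-dimethoxybenzene. In the forward direction the phenoxide of A3 displaces the chlorine at C1, the phenoxide of A4 the chlorine at C6, and photolysis releases the arene as the permethylated heptamer A1, which is the same compound as 31.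
- For it: the metal turns an electron-rich chloroarene into an acceptor that takes even di-ortho-substituted phenoxides under mild conditions. The first substitution should go to C1, which is meta to both methoxy groups and less crowded, so the order of addition sets the regiochemistry. It is the most convergent of all the plans; on this point it is stronger than the chosen route, which spends steps 12 to 17 on the same bonds.
- Against it: the second substitution, at C6, is ortho and para to methoxy donors and next to the newly attached bulky aryloxy group. The ruthenium fragment can move to the other electron-rich rings on heating or photolysis. The metal is used in stoichiometric amount.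
- Comparison: A3 still contains ring C and the B–O–C bond, which this plan does not make. It replaces only the ring E chemistry of the chosen route; the squarate ring expansion would be needed in any case, and what the chosen route offers in its place is a solution for ring C with cheap copper and SNAr chemistry at ring E.

**Alternative 2:** Ring D is built from acyclic parts by cutting C2–C3 and C5–C6. The aryloxymalonate A6 (rings E–F–G) supplies C3, C4 and C5 with the C4 ether oxygen, and the 3-aryloxyglutaconate A7 (rings A–B–C) supplies C2, C1 and C6 with the C1 ether oxygen. A base-mediated double Claisen condensation gives A5, the heptamer whose ring D is a 3,5-dihydroxy-2,6-diester.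
- For it: both hindered ether oxygens of ring D enter on carbons of open-chain precursors. This is the same idea as in the chosen strategy, applied to another ring. The union of two three-ring pieces late in the route is more convergent than the chosen plan.
- Against it: the hydrogen of A6 between two esters and an aryloxy group is the most acidic site, and its enolate makes both ester carbonyls poor acyl donors. The anion of A7 is ambident, and after the first acylation a deprotonated β-keto ester must acylate again in a crowded setting, with retro-Claisen cleavage as the easy escape. The two ester groups must later be removed by hydrolysis and double decarboxylation.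
- Comparison: the ethers of ring D are the easy ones in the chosen route (SNAr and Ullmann coupling at an unhindered carbon), so a new ring is built where none is needed, while ring C of A7 remains to be made. The chosen ring expansion is unimolecular, needs no base and has no competing enolisation.

**Alternative 3:** The E–O–F and F–O–G bonds are cut, and rings F and G are grown from two equivalents of syringic acid A10 on the ring D–E phenol A9, which carries chlorine on ring D. Aerobic copper–amine oxidation forms phenoxyl radicals; each chain-end oxygen couples at the carboxyl-bearing para carbon of the next unit with decarboxylation, which gives the tetramer A8 with a free C4 hydroxyl on ring G.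
- For it: it is the shortest conceivable access to the ring D–G part, with no halide, no boron reagent, a cheap building block and two ether bonds in one operation. In step economy it is clearly stronger than steps 12, 13 and 16 of the chosen route.
- Against it: the process is a chain growth, and nothing stops it at exactly two units; shorter and longer chains and homo-oligomers of A10 are expected, and redistribution through quinone ketals scrambles chain lengths. The phenoxyl radical of A9 has a methoxy-bearing para carbon, where oxidative demethylation to a quinone competes. The chlorine on ring D of A8 is a poor electrophile for the later copper coupling with the hindered ring C phenol.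
- Comparison: ring C is again untouched. The chosen route gives up brevity here for bonds that are made one at a time with defined partners.

Key step: step 9

**Assumptions:** 2-fluoro-4,6-dimethoxybenzaldehyde (26) is taken to be a catalogue compound. Cyclobutenones 15 and 16 are racemic; their single stereocentre is destroyed in step 9.

## Route

Step 1
Reactants: 1 4-bromo-2,6-dimethoxyphenol
Product: 2 2-(benzyloxy)-5-bromo-1,3-dimethoxybenzene
Conditions: BnBr, K2CO3, DMF, rt
Reagents that add atoms: benzyl bromide, BrCc1ccccc1
Why: Williamson O-benzylation of the phenoxide; the benzyl ether masks the hindered hydroxyl so that 2 can act only as the electrophile in step 2, and it is later removed by hydrogenolysis without touching methyl or diaryl ethers.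

Step 2
Reactants: 2 2-(benzyloxy)-5-bromo-1,3-dimethoxybenzene; 3 2,4,6-trimethoxyphenol
Product: 4 2-(benzyloxy)-1,3-dimethoxy-5-(2,4,6-trimethoxyphenoxy)benzene
Conditions: CuI (10 mol%), picolinic acid (20 mol%), K3PO4, DMSO, 90 °C, Ar
Reagents that add atoms: none
Why: Ullmann diaryl ether synthesis with the di-ortho-substituted phenol as nucleophile and a bromide without ortho substituents as electrophile; the picolinic acid–CuI system accepts hindered phenoxides, and exclusion of air protects the easily oxidised 3.

Step 3
Reactants: 4 2-(benzyloxy)-1,3-dimethoxy-5-(2,4,6-trimethoxyphenoxy)benzene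
Product: 5 2,6-dimethoxy-4-(2,4,6-trimethoxyphenoxy)phenol (ring A–B phenol)
Conditions: H2 (1 atm), 10% Pd/C, EtOAc–MeOH, rt
Reagents that add atoms: none
Why: Hydrogenolysis of the benzyl ether; no halogen or alkene is left in the molecule, and aryl methyl and diaryl ethers are inert.

Step 4
Reactants: 5 2,6-dimethoxy-4-(2,4,6-trimethoxyphenoxy)phenol; 6 trichloroethylene
Product: 8 2-{[(E)-1,2-dichloroethenyl]oxy}-1,3-dimethoxy-5-(2,4,6-trimethoxyphenoxy)benzene, via dichloroacetylene 7 (not isolated)
Conditions: K2CO3, DMF, 60 °C
Reagents that add atoms: none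
Why: The base eliminates HCl from 6 to give 7 in low stationary concentration, the phenoxide adds anti to this linear electrophile and protonation gives the (E)-dichlorovinyl ether; this is the known O-dichlorovinylation of phenols, and the two ortho methoxy groups do not hinder attack on an sp carbon.

Step 5
Reactants: 8 2-{[(E)-1,2-dichloroethenyl]oxy}-1,3-dimethoxy-5-(2,4,6-trimethoxyphenoxy)benzene
Product: 11 2-(ethynyloxy)-1,3-dimethoxy-5-(2,4,6-trimethoxyphenoxy)benzene, via aryl chloroethynyl ether 9 (not isolated), via lithium aryloxyacetylide 10 (not isolated)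
Conditions: n-BuLi (2.2 equiv), THF, −78 to −40 °C; MeOH, −78 °C
Reagents that add atoms: none
Why: Deprotonation and loss of LiCl give chloroalkyne 9, chlorine–lithium exchange gives acetylide 10 and protonation gives the terminal ynol ether (known conversion of dichlorovinyl ethers into ynol ethers); at −78 °C these events should outrun ortho-lithiation of the methoxyarenes, and 11 is used at once because aryl ynol ethers add water easily.

Step 6
Reactants: 11 2-(ethynyloxy)-1,3-dimethoxy-5-(2,4,6-trimethoxyphenoxy)benzene
Product: 12 tributyl{1-[2,6-dimethoxy-4-(2,4,6-trimethoxyphenoxy)phenoxy]ethenyl}stannane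
Conditions: Bu3SnH (slow addition), Pd(PPh3)4 (3 mol%), THF, 0 °C
Reagents that add atoms: tributyltin hydride, CCCC[SnH](CCCC)CCCC
Why: Hydrostannation of ynol ethers catalysed by zerovalent palladium is a syn addition that places tin on the oxygen-bearing carbon; with a terminal alkyne this gives the 1,1-disubstituted alkene with no geometric issue, and slow addition of the hydride limits its palladium-catalysed dimerisation.

Step 7
Reactants: 12 tributyl{1-[2,6-dimethoxy-4-(2,4,6-trimethoxyphenoxy)phenoxy]ethenyl}stannane; 13 dimethyl squarate (3,4-dimethoxycyclobut-3-ene-1,2-dione)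
Product: 15 racemic 4-{1-[2,6-dimethoxy-4-(2,4,6-trimethoxyphenoxy)phenoxy]ethenyl}-4-hydroxy-2,3-dimethoxycyclobut-2-en-1-one, via 1-aryloxyvinyllithium 14 (not isolated)
Conditions: n-BuLi, THF, −78 °C; then 13, THF, −78 °C; aq. NH4Cl
Reagents that add atoms: none
Why: Tin–lithium exchange gives 14 faster than any arene deprotonation at −78 °C, and 1,2-addition to one of the two equivalent carbonyl groups of 13 gives the tertiary alcohol (known addition of alkenyllithiums to squaric esters); the new stereocentre is not controlled and is erased in step 9.

Step 8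
Reactants: 15 racemic 4-{1-[2,6-dimethoxy-4-(2,4,6-trimethoxyphenoxy)phenoxy]ethenyl}-4-hydroxy-2,3-dimethoxycyclobut-2-en-1-one
Product: 16 racemic 4-[(tert-butyldimethylsilyl)oxy]-4-{1-[2,6-dimethoxy-4-(2,4,6-trimethoxyphenoxy)phenoxy]ethenyl}-2,3-dimethoxycyclobut-2-en-1-one
Conditions: TBSOTf, 2,6-lutidine, CH2Cl2, −78 to 0 °C
Reagents that add atoms: tert-butyldimethylsilyl trifluoromethanesulfonate, CC(C)(C)[Si](C)(C)OS(=O)(=O)C(F)(F)F
Why: Silylation of a hindered tertiary alcohol with the silyl triflate; excess 2,6-lutidine keeps the medium non-acidic so that neither the enol ether nor the vinylogous ester ionises, and the silyl group will mark the future C6 oxygen of ring C.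

Step 9
Reactants: 16 racemic 4-[(tert-butyldimethylsilyl)oxy]-4-{1-[2,6-dimethoxy-4-(2,4,6-trimethoxyphenoxy)phenoxy]ethenyl}-2,3-dimethoxycyclobut-2-en-1-one
Product: 19 4-[(tert-butyldimethylsilyl)oxy]-5-[2,6-dimethoxy-4-(2,4,6-trimethoxyphenoxy)phenoxy]-2,3-dimethoxyphenol (ring A–B–C trimer), via dienylketene 17 (not isolated), via cyclohexa-2,4-dienone 18 (not isolated)
Conditions: toluene (degassed, 0.01 M), 110 °C, Ar
Reagents that add atoms: none
Why: Heating opens the cyclobutenone by a conrotatory 4π electrocyclic reaction to the dienylketene 17; the silyloxy donor on the quaternary carbon turns outward, so the 1-aryloxyvinyl group turns inward and ends up cis to the ketene. Ring C then closes by a thermal disrotatory 6π electrocyclisation in which the ketene carbon (future C3) bonds to the vinyl CH2 (future C2) to give dienone 18, and proton transfer from that CH2 aromatises it to phenol 19. The closest known reaction type is the thermal ring expansion of 4-alkenyl-4-hydroxy- or 4-silyloxycyclobutenones made from squaric esters to tetraoxygenated hydroquinone derivatives (Moore rearrangement), which includes 1-alkoxyvinyl cases. No stereocentre is formed, and the single stereocentre of racemic 16 disappears. The only selectivity needed is the torquoselectivity of the ring opening, which the oxygen donor on that carbon secures; a ketene of the wrong geometry has no hydroxyl to trap it and can only reclose to 16, so material is funnelled through 17. The regiochemistry of ring C is fixed by connectivity: the squarate carbons become C3 to C6, the vinyl carbons become C1 and C2, and the ring B oxygen is already on C1. The silyl group stays on the C6 oxygen, para to the new C3 hydroxyl and out of reach for transfer, which keeps the two oxygens distinct.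

Step 10
Reactants: 19 4-[(tert-butyldimethylsilyl)oxy]-5-[2,6-dimethoxy-4-(2,4,6-trimethoxyphenoxy)phenoxy]-2,3-dimethoxyphenol
Product: 20 tert-butyl{6-[2,6-dimethoxy-4-(2,4,6-trimethoxyphenoxy)phenoxy]-2,3,4-trimethoxyphenoxy}dimethylsilane
Conditions: MeI, K2CO3, acetone, rt
Reagents that add atoms: iodomethane, CI
Why: Williamson O-methylation of the only free phenol; the aryl silyl ether, shielded by two ortho substituents, is expected to survive anhydrous carbonate in acetone at room temperature.

Step 11
Reactants: 20 tert-butyl{6-[2,6-dimethoxy-4-(2,4,6-trimethoxyphenoxy)phenoxy]-2,3,4-trimethoxyphenoxy}dimethylsilane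
Product: 21 6-[2,6-dimethoxy-4-(2,4,6-trimethoxyphenoxy)phenoxy]-2,3,4-trimethoxyphenol (ring A–B–C phenol)
Conditions: Bu4NF, AcOH, THF, 0 °C, Ar
Reagents that add atoms: none
Why: Fluoride cleavage of the aryl silyl ether; buffering with acetic acid avoids a free, air-sensitive phenoxide of this electron-rich ring.

Step 12
Reactants: 1 4-bromo-2,6-dimethoxyphenol; 22 (3,4,5-trimethoxyphenyl)boronic acid
Product: 23 5-bromo-1,3-dimethoxy-2-(3,4,5-trimethoxyphenoxy)benzene (ring F–G bromide)
Conditions: Cu(OAc)2, pyridine, 4 Å MS, CH2Cl2, air, rt
Reagents that add atoms: none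
Why: Chan–Lam oxidative O-arylation at room temperature, chosen because it leaves the aryl bromide untouched, which an Ullmann coupling of 1 would not; the boronic acid has no ortho substituent, and di-ortho-substituted phenols are accepted in this coupling.

Step 13
Reactants: 23 5-bromo-1,3-dimethoxy-2-(3,4,5-trimethoxyphenoxy)benzene
Product: 25 [3,5-dimethoxy-4-(3,4,5-trimethoxyphenoxy)phenyl]boronic acid, via aryllithium 24 (not isolated)
Conditions: n-BuLi, THF, −78 °C; B(OiPr)3, −78 °C to rt; aq. HCl
Reagents that add atoms: triisopropyl borate, CC(C)OB(OC(C)C)OC(C)C; water, O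
Why: Bromine–lithium exchange at −78 °C, trapping of 24 with the borate and acidic hydrolysis; only the C–Br bond reacts, and the aryllithium is short-lived enough at this temperature not to metalate the methoxylated rings.

Step 14
Reactants: 1 4-bromo-2,6-dimethoxyphenol; 26 2-fluoro-4,6-dimethoxybenzaldehyde
Product: 27 2-(4-bromo-2,6-dimethoxyphenoxy)-4,6-dimethoxybenzaldehyde (ring D–E aldehyde)
Conditions: K2CO3, DMF, 120 °C
Reagents that add atoms: none
Why: SNAr by addition–elimination: the ortho formyl group stabilises the Meisenheimer intermediate, and both methoxy groups are meta to the fluorinated carbon and so do not deactivate it; without copper the C–Br bond of 1 is inert.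

Step 15
Reactants: 27 2-(4-bromo-2,6-dimethoxyphenoxy)-4,6-dimethoxybenzaldehyde
Product: 29 2-(4-bromo-2,6-dimethoxyphenoxy)-4,6-dimethoxyphenol (ring D–E phenol), via aryl formate 28 (not isolated)
Conditions: mCPBA, CH2Cl2, 0 °C to rt; aq. Na2SO3 wash; K2CO3 (cat.), MeOH, rt
Reagents that add atoms: 3-chloroperoxybenzoic acid, OOC(=O)c1cccc(Cl)c1
Why: Dakin-type Baeyer–Villiger oxidation: the electron-rich trioxygenated aryl group migrates in the Criegee intermediate to give formate 28, and mild methanolysis releases the phenol that becomes the C6 oxygen of ring E.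

Step 16
Reactants: 29 2-(4-bromo-2,6-dimethoxyphenoxy)-4,6-dimethoxyphenol; 25 [3,5-dimethoxy-4-(3,4,5-trimethoxyphenoxy)phenyl]boronic acid
Product: 30 5-bromo-2-{3,5-dimethoxy-2-[3,5-dimethoxy-4-(3,4,5-trimethoxyphenoxy)phenoxy]phenoxy}-1,3-dimethoxybenzene (ring D–E–F–G bromide)
Conditions: Cu(OAc)2, pyridine, 4 Å MS, CH2Cl2, air, rt
Reagents that add atoms: none
Why: Chan–Lam O-arylation, used here for chemoselectivity: the bromine on ring D is needed in step 17 and would compete in any Ullmann coupling of 29; the boron partner 25 is unhindered, which is the more sensitive side in this reaction.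

Step 17
Reactants: 21 6-[2,6-dimethoxy-4-(2,4,6-trimethoxyphenoxy)phenoxy]-2,3,4-trimethoxyphenol; 30 ring D–E–F–G bromide
Product: 31 heptadeca-O-methyl ether of the target (permethylated ring A–G heptamer)
Conditions: CuI (20 mol%), picolinic acid (40 mol%), K3PO4, DMSO, 100 °C, Ar
Reagents that add atoms: none
Why: Ullmann coupling of the di-ortho-substituted phenoxide of 21 with the ring D bromide, which has hydrogen at both ortho positions; each partner has one reactive group only, and the ligand system is suited to hindered phenoxides.

Step 18
Reactants: 31 permethylated ring A–G heptamer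
Product: 32 CNP0351377.0 (ring A–G heptamer with seventeen free hydroxyls)
Conditions: BBr3 (excess), CH2Cl2, −78 °C to rt; MeOH, then H2O, Ar
Reagents that add atoms: none
Why: Lewis-acid cleavage of all seventeen aryl methyl ethers (boron binds the ether oxygen, bromide removes the methyl group by SN2); the diaryl ether carbons cannot be attacked in this way, and work-up under argon protects the pyrogallol-type rings.

## Compound list

1 | 4-bromo-2,6-dimethoxyphenol | COc1cc(Br)cc(OC)c1O | starting material
2 | 2-(benzyloxy)-5-bromo-1,3-dimethoxybenzene | COc1cc(Br)cc(OC)c1OCc1ccccc1 | intermediate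
3 | 2,4,6-trimethoxyphenol | COc1cc(OC)c(O)c(OC)c1 | starting material
4 | 2-(benzyloxy)-1,3-dimethoxy-5-(2,4,6-trimethoxyphenoxy)benzene | COc1cc(OC)c(Oc2cc(OC)c(OCc3ccccc3)c(OC)c2)c(OC)c1 | intermediate
5 | 2,6-dimethoxy-4-(2,4,6-trimethoxyphenoxy)phenol (ring A–B phenol) | COc1cc(OC)c(Oc2cc(OC)c(O)c(OC)c2)c(OC)c1 | intermediate
6 | trichloroethylene | ClC=C(Cl)Cl | starting material
7 | dichloroacetylene | ClC#CCl | intermediate
8 | 2-{[(E)-1,2-dichloroethenyl]oxy}-1,3-dimethoxy-5-(2,4,6-trimethoxyphenoxy)benzene | COc1cc(OC)c(Oc2cc(OC)c(O/C(Cl)=C\Cl)c(OC)c2)c(OC)c1 | intermediate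
9 | 2-[(chloroethynyl)oxy]-1,3-dimethoxy-5-(2,4,6-trimethoxyphenoxy)benzene | COc1cc(OC)c(Oc2cc(OC)c(OC#CCl)c(OC)c2)c(OC)c1 | intermediate
10 | {[2,6-dimethoxy-4-(2,4,6-trimethoxyphenoxy)phenoxy]ethynyl}lithium | COc1cc(OC)c(Oc2cc(OC)c(OC#C[Li])c(OC)c2)c(OC)c1 | intermediate
11 | 2-(ethynyloxy)-1,3-dimethoxy-5-(2,4,6-trimethoxyphenoxy)benzene | COc1cc(OC)c(Oc2cc(OC)c(OC#C)c(OC)c2)c(OC)c1 | intermediate
12 | tributyl{1-[2,6-dimethoxy-4-(2,4,6-trimethoxyphenoxy)phenoxy]ethenyl}stannane | COc1cc(OC)c(Oc2cc(OC)c(OC(=C)[Sn](CCCC)(CCCC)CCCC)c(OC)c2)c(OC)c1 | intermediate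
13 | dimethyl squarate (3,4-dimethoxycyclobut-3-ene-1,2-dione) | COC1=C(OC)C(=O)C1=O | starting material
14 | {1-[2,6-dimethoxy-4-(2,4,6-trimethoxyphenoxy)phenoxy]ethenyl}lithium | COc1cc(OC)c(Oc2cc(OC)c(OC(=C)[Li])c(OC)c2)c(OC)c1 | intermediate
15 | racemic 4-{1-[2,6-dimethoxy-4-(2,4,6-trimethoxyphenoxy)phenoxy]ethenyl}-4-hydroxy-2,3-dimethoxycyclobut-2-en-1-one | COc1cc(OC)c(Oc2cc(OC)c(OC(=C)C3(O)C(OC)=C(OC)C3=O)c(OC)c2)c(OC)c1 | intermediate
16 | racemic 4-[(tert-butyldimethylsilyl)oxy]-4-{1-[2,6-dimethoxy-4-(2,4,6-trimethoxyphenoxy)phenoxy]ethenyl}-2,3-dimethoxycyclobut-2-en-1-one | COc1cc(OC)c(Oc2cc(OC)c(OC(=C)C3(O[Si](C)(C)C(C)(C)C)C(OC)=C(OC)C3=O)c(OC)c2)c(OC)c1 | intermediate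
17 | dienylketene: (3Z)-5-aryloxy-4-[(tert-butyldimethylsilyl)oxy]-2,3-dimethoxyhexa-1,3,5-trien-1-one, aryl = 2,6-dimethoxy-4-(2,4,6-trimethoxyphenoxy)phenyl, vinyl group cis to the ketene | COc1cc(OC)c(Oc2cc(OC)c(OC(=C)/C(O[Si](C)(C)C(C)(C)C)=C(OC)\C(OC)=C=O)c(OC)c2)c(OC)c1 | intermediate
18 | 5-aryloxy-4-[(tert-butyldimethylsilyl)oxy]-2,3-dimethoxycyclohexa-2,4-dien-1-one, aryl as in 17 | COc1cc(OC)c(Oc2cc(OC)c(OC3=C(O[Si](C)(C)C(C)(C)C)C(OC)=C(OC)C(=O)C3)c(OC)c2)c(OC)c1 | intermediate
19 | 4-[(tert-butyldimethylsilyl)oxy]-5-[2,6-dimethoxy-4-(2,4,6-trimethoxyphenoxy)phenoxy]-2,3-dimethoxyphenol | COc1cc(OC)c(Oc2cc(OC)c(Oc3cc(O)c(OC)c(OC)c3O[Si](C)(C)C(C)(C)C)c(OC)c2)c(OC)c1 | intermediate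
20 | tert-butyl{6-[2,6-dimethoxy-4-(2,4,6-trimethoxyphenoxy)phenoxy]-2,3,4-trimethoxyphenoxy}dimethylsilane | COc1cc(OC)c(Oc2cc(OC)c(Oc3cc(OC)c(OC)c(OC)c3O[Si](C)(C)C(C)(C)C)c(OC)c2)c(OC)c1 | intermediate
21 | 6-[2,6-dimethoxy-4-(2,4,6-trimethoxyphenoxy)phenoxy]-2,3,4-trimethoxyphenol | COc1cc(OC)c(Oc2cc(OC)c(Oc3cc(OC)c(OC)c(OC)c3O)c(OC)c2)c(OC)c1 | intermediate
22 | (3,4,5-trimethoxyphenyl)boronic acid | COc1cc(B(O)O)cc(OC)c1OC | starting material
23 | 5-bromo-1,3-dimethoxy-2-(3,4,5-trimethoxyphenoxy)benzene | COc1cc(Br)cc(OC)c1Oc1cc(OC)c(OC)c(OC)c1 | intermediate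
24 | [3,5-dimethoxy-4-(3,4,5-trimethoxyphenoxy)phenyl]lithium | [Li]c1cc(OC)c(Oc2cc(OC)c(OC)c(OC)c2)c(OC)c1 | intermediate
25 | [3,5-dimethoxy-4-(3,4,5-trimethoxyphenoxy)phenyl]boronic acid | COc1cc(B(O)O)cc(OC)c1Oc1cc(OC)c(OC)c(OC)c1 | intermediate
26 | 2-fluoro-4,6-dimethoxybenzaldehyde | COc1cc(F)c(C=O)c(OC)c1 | starting material
27 | 2-(4-bromo-2,6-dimethoxyphenoxy)-4,6-dimethoxybenzaldehyde | COc1cc(OC)c(C=O)c(Oc2c(OC)cc(Br)cc2OC)c1 | intermediate
28 | 2-(4-bromo-2,6-dimethoxyphenoxy)-4,6-dimethoxyphenyl formate | COc1cc(OC)c(OC=O)c(Oc2c(OC)cc(Br)cc2OC)c1 | intermediate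
29 | 2-(4-bromo-2,6-dimethoxyphenoxy)-4,6-dimethoxyphenol | COc1cc(OC)c(O)c(Oc2c(OC)cc(Br)cc2OC)c1 | intermediate
30 | 5-bromo-2-{3,5-dimethoxy-2-[3,5-dimethoxy-4-(3,4,5-trimethoxyphenoxy)phenoxy]phenoxy}-1,3-dimethoxybenzene | COc1cc(Br)cc(OC)c1Oc1cc(OC)cc(OC)c1Oc1cc(OC)c(Oc2cc(OC)c(OC)c(OC)c2)c(OC)c1 | intermediate
31 | heptadeca-O-methyl ether of the target (permethylated ring A–G heptamer) | COc1cc(OC)c(Oc2cc(OC)c(Oc3cc(OC)c(OC)c(OC)c3Oc3cc(OC)c(Oc4cc(OC)cc(OC)c4Oc4cc(OC)c(Oc5cc(OC)c(OC)c(OC)c5)c(OC)c4)c(OC)c3)c(OC)c2)c(OC)c1 | intermediate
32 | CNP0351377.0, ring A–G heptamer with seventeen free hydroxyls | Oc1cc(O)c(Oc2cc(O)c(Oc3cc(O)c(O)c(O)c3Oc3cc(O)c(Oc4cc(O)cc(O)c4Oc4cc(O)c(Oc5cc(O)c(O)c(O)c5)c(O)c4)c(O)c3)c(O)c2)c(O)c1 | target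

## Step count and least certain steps

Total step count: 18. Longest linear sequence: 13 steps (steps 1 to 11, then 17 and 18). Steps 12 to 16 form the convergent branch to 30.

**Step 9 (key step).** The ring expansion itself is well founded; the weak point is the silyl label. Loss of the silyl group during the thermolysis, or air oxidation of the very electron-rich silyloxyphenol, would erase the distinction between the C3 and C6 oxygens. Crowding at the quaternary carbon between the silyl ether and the bulky aryloxyvinyl group may also slow the inward rotation, so that decomposition of the enol ether competes.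
Fallback: the route sets out from the free alcohol 15, which is heated in degassed toluene as the classical hydroxy variant of the same ring expansion. This gives the hydroquinone 5-[2,6-dimethoxy-4-(2,4,6-trimethoxyphenoxy)phenoxy]-2,3-dimethoxybenzene-1,4-diol F1, kept under argon. The two hydroxyls are then told apart by their surroundings and not by a label: one equivalent of iodomethane with K2CO3 in acetone should methylate the C3 hydroxyl, which has a hydrogen neighbour, in preference to the C6 hydroxyl, which lies between the aryloxy and a methoxy group. This returns to phenol 21 and saves steps 8, 10 and 11. The selectivity rests on sterics alone, which is why the silyl route is preferred.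

**Step 6.** Tin may be delivered in part to the terminal carbon, since an aryloxy group polarises the alkyne less than an alkoxy group, and the α-stannyl enol ether may lose tin by protonation on silica.
Fallback: from ynol ether 11, one equivalent of dry HBr in CH2Cl2 at −78 °C adds in the Markovnikov sense, because protonation at the terminal carbon gives the oxygen-stabilised cation. The product is 2-[(1-bromoethenyl)oxy]-1,3-dimethoxy-5-(2,4,6-trimethoxyphenoxy)benzene F2. Bromine–lithium exchange with t-BuLi (2 equiv) in THF at −78 °C then gives vinyllithium 14, and the route continues with the addition to 13 in step 7. No tin is used.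

**Step 16.** Divalent copper in air may oxidise the electron-rich phenol 29, which has a methoxy group para to the hydroxyl, with oxidative demethylation to a quinone. The hindered phenoxide may also transmetalate slowly, so that the boronic acid is consumed by protodeboronation and homocoupling.
Fallback: the order of assembly is changed so that only Ullmann couplings with one phenol and one bromide are used. Phenol 21 is coupled with bromo aldehyde 27 (CuI, picolinic acid, K3PO4, DMSO) to give the ring A–B–C–D–E aldehyde F3. Baeyer–Villiger oxidation with mCPBA gives the ring A–B–C–D–E formate F4, and methanolysis gives the ring A–B–C–D–E phenol F5, with its hydroxyl at C6 of ring E. A second Ullmann coupling of F5 with the ring F–G bromide 23 comes back to 31. Compounds 25, 29 and 30 are then not needed, at the price of a longer linear sequence on material that has passed the key step.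

**Step 17.** Both partners are large, and the phenoxide is di-ortho-substituted and electron-rich. A slow coupling would leave time for reductive loss of bromine from 30 and for oxidative decay of the phenoxide of 21 at 100 °C.
Fallback: from bromide 30, bromine–lithium exchange (n-BuLi, THF, −78 °C), B(OiPr)3 and acidic work-up give the ring D–E–F–G boronic acid F6. This is joined to phenol 21 by Chan–Lam coupling (Cu(OAc)2, pyridine, CH2Cl2, rt), which comes back to 31 without prolonged heating of the phenoxide.

**Step 18.** Seventeen ethers must be cleaved. Boron bound to neighbouring oxygens uses up reagent, and partly demethylated borates may precipitate, so incomplete cleavage is likely. The free polyphenol is also oxidised during chromatography.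
Fallback: from 31, the crude product of the BBr3 treatment is not isolated but acetylated (Ac2O, pyridine) to the heptadecaacetate of the target F7. F7 is stable to air and to silica, so under-demethylated material can be separated and returned to BBr3. Acid-catalysed methanolysis (HCl in MeOH, rt, Ar) of pure F7 then gives 32 with only volatile by-products.

## Further compounds

F1 | step 9 | 5-[2,6-dimethoxy-4-(2,4,6-trimethoxyphenoxy)phenoxy]-2,3-dimethoxybenzene-1,4-diol | COc1cc(OC)c(Oc2cc(OC)c(Oc3cc(O)c(OC)c(OC)c3O)c(OC)c2)c(OC)c1
F2 | step 6 | 2-[(1-bromoethenyl)oxy]-1,3-dimethoxy-5-(2,4,6-trimethoxyphenoxy)benzene | COc1cc(OC)c(Oc2cc(OC)c(OC(Br)=C)c(OC)c2)c(OC)c1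
F3 | step 16 | ring A–B–C–D–E aldehyde (permethylated, formyl group at C6 of ring E) | COc1cc(OC)c(Oc2cc(OC)c(Oc3cc(OC)c(OC)c(OC)c3Oc3cc(OC)c(Oc4cc(OC)cc(OC)c4C=O)c(OC)c3)c(OC)c2)c(OC)c1
F4 | step 16 | ring A–B–C–D–E formate (permethylated, formyloxy group at C6 of ring E) | COc1cc(OC)c(Oc2cc(OC)c(Oc3cc(OC)c(OC)c(OC)c3Oc3cc(OC)c(Oc4cc(OC)cc(OC)c4OC=O)c(OC)c3)c(OC)c2)c(OC)c1
F5 | step 16 | ring A–B–C–D–E phenol (permethylated, free hydroxyl at C6 of ring E) | COc1cc(OC)c(Oc2cc(OC)c(Oc3cc(OC)c(OC)c(OC)c3Oc3cc(OC)c(Oc4cc(OC)cc(OC)c4O)c(OC)c3)c(OC)c2)c(OC)c1
F6 | step 17 | ring D–E–F–G boronic acid, (4-{3,5-dimethoxy-2-[3,5-dimethoxy-4-(3,4,5-trimethoxyphenoxy)phenoxy]phenoxy}-3,5-dimethoxyphenyl)boronic acid | COc1cc(B(O)O)cc(OC)c1Oc1cc(OC)cc(OC)c1Oc1cc(OC)c(Oc2cc(OC)c(OC)c(OC)c2)c(OC)c1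
F7 | step 18 | heptadecaacetate of the target | CC(=O)Oc1cc(OC(C)=O)c(Oc2cc(OC(C)=O)c(Oc3cc(OC(C)=O)c(OC(C)=O)c(OC(C)=O)c3Oc3cc(OC(C)=O)c(Oc4cc(OC(C)=O)cc(OC(C)=O)c4Oc4cc(OC(C)=O)c(Oc5cc(OC(C)=O)c(OC(C)=O)c(OC(C)=O)c5)c(OC(C)=O)c4)c(OC(C)=O)c3)c(OC(C)=O)c2)c(OC(C)=O)c1
A1 | alternative 1 | permethylated ring A–G heptamer (identical with 31) | COc1cc(OC)c(Oc2cc(OC)c(Oc3cc(OC)c(OC)c(OC)c3Oc3cc(OC)c(Oc4cc(OC)cc(OC)c4Oc4cc(OC)c(Oc5cc(OC)c(OC)c(OC)c5)c(OC)c4)c(OC)c3)c(OC)c2)c(OC)c1
A2 | alternative 1 | (η5-cyclopentadienyl)(η6-1,2-dichloro-3,5-dimethoxybenzene)ruthenium hexafluorophosphate, written as its components | COc1cc(OC)c(Cl)c(Cl)c1.[cH-]1cccc1.[Ru+2].F[P-](F)(F)(F)(F)F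
A3 | alternative 1 | ring A–B–C–D phenol (permethylated, free hydroxyl at C4 of ring D) | COc1cc(OC)c(Oc2cc(OC)c(Oc3cc(OC)c(OC)c(OC)c3Oc3cc(OC)c(O)c(OC)c3)c(OC)c2)c(OC)c1
A4 | alternative 1 | 3,5-dimethoxy-4-(3,4,5-trimethoxyphenoxy)phenol (ring F–G phenol) | COc1cc(O)cc(OC)c1Oc1cc(OC)c(OC)c(OC)c1
A5 | alternative 2 | heptamer with ring D as a 3,5-dihydroxy-2,6-bis(methoxycarbonyl) ring | COc1cc(OC)c(Oc2cc(OC)c(Oc3cc(OC)c(OC)c(OC)c3Oc3c(C(=O)OC)c(O)c(Oc4cc(OC)cc(OC)c4Oc4cc(OC)c(Oc5cc(OC)c(OC)c(OC)c5)c(OC)c4)c(O)c3C(=O)OC)c(OC)c2)c(OC)c1
A6 | alternative 2 | dimethyl 2-(ring E–F–G aryloxy)malonate | COC(=O)C(Oc1cc(OC)cc(OC)c1Oc1cc(OC)c(Oc2cc(OC)c(OC)c(OC)c2)c(OC)c1)C(=O)OC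
A7 | alternative 2 | dimethyl 3-(ring A–B–C aryloxy)pent-2-enedioate (double-bond geometry not specified) | COC(=O)CC(=CC(=O)OC)Oc1c(Oc2c(OC)cc(Oc3c(OC)cc(OC)cc3OC)cc2OC)cc(OC)c(OC)c1OC
A8 | alternative 3 | ring D–E–F–G tetramer with chlorine at C1 of ring D and free C4 hydroxyl on ring G | Oc1c(OC)cc(Oc2c(OC)cc(Oc3c(OC)cc(OC)cc3Oc3c(OC)cc(Cl)cc3OC)cc2OC)cc1OC
A9 | alternative 3 | 2-(4-chloro-2,6-dimethoxyphenoxy)-4,6-dimethoxyphenol (ring D–E phenol) | COc1cc(OC)c(O)c(Oc2c(OC)cc(Cl)cc2OC)c1
A10 | alternative 3 | syringic acid (4-hydroxy-3,5-dimethoxybenzoic acid) | COc1cc(C(=O)O)cc(OC)c1O
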